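**Retrosynthetic overview**
1. Cut the diaryl ether C–O bond on the ring B side: target ⇒ ring A phenol 5 (2,3,5-tribromo-6-methoxyphenol) + a 2-hydroxyaryl cation equivalent, the ortho-quinone diazide 7 (proposed new Rh-carbene O–H insertion, last step).
2. 7 ⇐ 2-amino-4,6-dibromophenol 6 by diazotisation; the ring B bromine pattern is bought.
3. 5 ⇐ 3,5-dibromo-2-methoxyphenol 4 (ortho-bromination) ⇐ aldehyde 2 (Baeyer–Villiger) ⇐ 3,5-dibromosalicylaldehyde 1 (O-methylation).
4. No ring is built: both benzene rings are bought. Ring A is finished first (its C6 bromine last), and ring B is joined in the final step.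

Assumption: the SMILES has no stereocentre and the diaryl ether rotates freely, so the target is achiral and "single enantiomer" is taken to mean the single constitutional isomer drawn.

**Route**

Step 1
Reactants: 1 3,5-dibromo-2-hydroxybenzaldehyde
Product: 2 3,5-dibromo-2-methoxybenzaldehyde
Conditions: MeI (1.5 equiv), K2CO3 (1.5 equiv), DMF, 40 °C
Reagents that add atoms: iodomethane, CI
Why: Williamson ether synthesis, in which the acidic phenol is deprotonated by K2CO3 and the phenoxide is methylated by MeI (SN2); no stereocentre is formed.

Step 2
Reactants: 2 3,5-dibromo-2-methoxybenzaldehyde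
Product: 4 3,5-dibromo-2-methoxyphenol, via 3,5-dibromo-2-methoxyphenyl formate 3 (not isolated)
Conditions: mCPBA (1.5 equiv), CH2Cl2, 40 °C; then K2CO3 (cat.), MeOH, rt
Reagents that add atoms: meta-chloroperoxybenzoic acid (mCPBA), O=C(OO)c1cccc(Cl)c1
Why: Baeyer–Villiger (Dakin-type) oxidation, in which the peracid adds to the aldehyde and the aryl group, helped by the ortho-methoxy donor, migrates to oxygen to give the aryl formate, which base-catalysed methanolysis cleaves to the phenol; no stereocentre is formed.

Step 3
Reactants: 4 3,5-dibromo-2-methoxyphenol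
Product: 5 2,3,5-tribromo-6-methoxyphenol
Conditions: NBS (1.05 equiv), i-Pr2NH (10 mol %), CH2Cl2, 0 °C to rt
Reagents that add atoms: N-bromosuccinimide, O=C1CCC(=O)N1Br
Why: Amine-mediated ortho-selective electrophilic aromatic bromination, in which the N-bromoamine made in the flask is delivered by hydrogen bonding to the phenol OH onto the only free ortho carbon, while the para carbon is shielded between two bromines; no stereocentre is formed.

Step 4
Reactants: 6 2-amino-4,6-dibromophenol
Product: 7 2,4-dibromo-6-diazocyclohexa-2,4-dien-1-one (the ortho-quinone diazide, i.e. the inner diazonium phenolate)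
Conditions: t-BuONO (1.3 equiv), AcOH (cat.), MeCN, 0 °C, dark; kept cold in solution behind a shield, not stored dry
Reagents that add atoms: tert-butyl nitrite, CC(C)(C)ON=O
Why: Diazotisation of an ortho-aminophenol with an alkyl nitrite, after which the acidic phenol loses its proton to give the neutral diazo oxide, so the future C–O position is fixed at the former C–N carbon; no stereocentre is formed.

Step 5
Reactants: 5 2,3,5-tribromo-6-methoxyphenol; 7 2,4-dibromo-6-diazocyclohexa-2,4-dien-1-one
Product: 8 2,4-dibromo-6-(2,3,5-tribromo-6-methoxyphenoxy)phenol (target)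
Conditions: Rh2(esp)2 (1 mol %), 4 Å MS, PhCF3, 40 °C, dark; 7 (1.0 equiv) added by syringe pump over 4 h to 5 (1.5 equiv, excess recovered)
Reagents that add atoms: none
Why: Proposed new method: Rh2(esp)2 takes N2 out of the ortho-quinone diazide 7 and carries a strongly electrophilic quinoid carbene at the carbon next to the carbonyl, the oxygen of the hindered but acidic phenol 5 adds to that carbon, and a proton shift onto the dienone oxygen re-aromatises ring B, so the diaryl ether bond forms exactly at the former C–N carbon and the ortho-OH is left free without base, copper or palladium that could touch the five C–Br bonds; the closest known reaction type is Rh(II)-carbenoid O–H insertion of diazo carbonyl compounds into phenols and alcohols (and quinoid-carbene transfer from quinone diazides in cyclopropanation and C–H arylation), which to my knowledge has not been shown for a monocyclic ortho-benzoquinone diazide as 2-hydroxyaryl cation equivalent with a 2,6-disubstituted polybromophenol; no stereocentre is formed.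

**Compound list**

1 | 3,5-dibromo-2-hydroxybenzaldehyde | O=Cc1cc(Br)cc(Br)c1O | starting material
2 | 3,5-dibromo-2-methoxybenzaldehyde | COc1c(C=O)cc(Br)cc1Br | intermediate
3 | 3,5-dibromo-2-methoxyphenyl formate | COc1c(OC=O)cc(Br)cc1Br | intermediate (not isolated)
4 | 3,5-dibromo-2-methoxyphenol | COc1c(O)cc(Br)cc1Br | intermediate
5 | 2,3,5-tribromo-6-methoxyphenol | COc1c(O)c(Br)c(Br)cc1Br | intermediate
6 | 2-amino-4,6-dibromophenol | Nc1cc(Br)cc(Br)c1O | starting material
7 | 2,4-dibromo-6-diazocyclohexa-2,4-dien-1-one | O=C1C(Br)=CC(Br)=CC1=[N+]=[N-] | intermediate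
8 | 2,4-dibromo-6-(2,3,5-tribromo-6-methoxyphenoxy)phenol | COc1c(Br)cc(Br)c(Br)c1Oc1cc(Br)cc(Br)c1O | target

**Step count**

Total step count: 5. Longest linear sequence: 4 steps (1 → 2 → 4 → 5 → 8; steps 1, 2, 3 and 5). Step 4 is the one-step side branch to 7.

**Three steps most likely to fail**

Step 5 (the proposed new O–H insertion). The risks are carbene dimerisation to the azine, ring contraction of the carbene, a second insertion into the OH of the product, and low reactivity of the shielded phenol. The fallback uses known chemistry only, sets out from 5 and comes back at 8. The phenoxide of 5 displaces fluoride from 2-fluorobenzaldehyde (K2CO3, DMAc, 130 °C, SNAr activated by the ortho-formyl group) to give 2-(2,3,5-tribromo-6-methoxyphenoxy)benzaldehyde F1. Baeyer–Villiger oxidation (mCPBA, CH2Cl2) gives 2-(2,3,5-tribromo-6-methoxyphenoxy)phenyl formate F2, which is methanolysed in the same flask (K2CO3 cat., MeOH) to 2-(2,3,5-tribromo-6-methoxyphenoxy)phenol F3. NBS (2.05 equiv, MeCN, 0 °C to rt) then brominates ring B ortho and para to its free OH, while ring A is deactivated by three bromines, and gives 8.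

Step 3 (regiochemistry at C6 against C4, and over-bromination). The fallback sets out from 2 and comes back at 5, and replaces phenol-controlled bromination by formyl-directed C–H activation. Pd(OAc)2 (10 mol %) with a catalytic amino-acid transient directing group and NBS (DCE, TFA additive, 60 °C) brominates the only C–H next to the formyl group and gives 2,3,5-tribromo-6-methoxybenzaldehyde F4. Baeyer–Villiger oxidation (mCPBA, CH2Cl2) gives 2,3,5-tribromo-6-methoxyphenyl formate F5, and methanolysis (K2CO3 cat., MeOH) gives 5.

Step 2 (hydride instead of aryl migration, giving the benzoic acid, because the ring carries two bromines and a twisted methoxy group). The fallback sets out from 1 and comes back at 4, and uses the free phenoxide to drive the aryl shift. Classical Dakin oxidation of 1 (H2O2, aq NaOH, 0 °C to rt, then acid work-up) gives 3,5-dibromo-2-hydroxyphenyl formate F6, which is hydrolysed in the flask to 3,5-dibromobenzene-1,2-diol F7. Monomethylation with MeI (1.0 equiv) and Li2CO3 (1.0 equiv) in DMF at 40 °C goes to the more acidic OH, the one flanked by bromine and para to the second bromine, and gives 4.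

**Further compounds**

F1 | step 5 | 2-(2,3,5-tribromo-6-methoxyphenoxy)benzaldehyde | COc1c(Br)cc(Br)c(Br)c1Oc1ccccc1C=O
F2 | step 5 | 2-(2,3,5-tribromo-6-methoxyphenoxy)phenyl formate | COc1c(Br)cc(Br)c(Br)c1Oc1ccccc1OC=O
F3 | step 5 | 2-(2,3,5-tribromo-6-methoxyphenoxy)phenol | COc1c(Br)cc(Br)c(Br)c1Oc1ccccc1O
F4 | step 3 | 2,3,5-tribromo-6-methoxybenzaldehyde | COc1c(C=O)c(Br)c(Br)cc1Br
F5 | step 3 | 2,3,5-tribromo-6-methoxyphenyl formate | COc1c(OC=O)c(Br)c(Br)cc1Br
F6 | step 2 | 3,5-dibromo-2-hydroxyphenyl formate | O=COc1cc(Br)cc(Br)c1O
F7 | step 2 | 3,5-dibromobenzene-1,2-diol | Oc1cc(Br)cc(Br)c1O
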